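No constant of this flask is known to me, so I replace the curves by their means and keep two rates.

all flasks: gas 2.5 mM (held)
- winter: left-handed substrate 0.050 M; right-handed substrate 0.050 M; free catalyst 70 µM; run made earlier
- dawn: left-handed substrate 0.050 M; right-handed substrate 0.050 M; free catalyst 110 µM; run made earlier
- summer: left-handed substrate 0.075 M; right-handed substrate 0.075 M; free catalyst 50 µM; run made earlier
- flask: left-handed substrate 0.050 M; right-handed substrate 0.050 M; free catalyst 50 µM; time 5.0 d

- winter (time / d: right-handed substrate / %, left-handed substrate / %): 0.250: 49.2, 47.9; 0.333: 50.3, 47.7; 0.500: 50.4, 49.5; 0.833: 50.3, 47.5; 1.25: 48.3, 45.8; 2.08: 49.0, 44.0; 3.00: 46.9, 39.4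
- dawn (time / d: right-handed substrate / %, left-handed substrate / %): 0.167: 49.6, 50.6; 0.500: 49.6, 48.9; 0.833: 48.8, 46.0; 1.25: 48.2, 44.4; 1.67: 45.8, 42.4; 2.50: 45.8, 41.8; 3.00: 44.1, 39.2
- summer (time / d: right-handed substrate / %, left-handed substrate / %): 0.250: 49.3, 50.3; 0.833: 50.6, 49.0; 1.25: 50.0, 46.9; 2.00: 47.7, 46.9; 3.00: 48.9, 46.2

(readings scatter by 1 percentage point)

- free catalyst is single-handed; left-handed substrate and right-handed substrate are mirror images of each other, charged as a racemate, each of them at the stated concentration
- the earlier runs were read with a standard deviation of 1 percentage point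
- at the start none of the gas is in solution

- whether the excess of right-handed substrate over left-handed substrate among what is left of the two reaches 99% by 5.0 d (no / yes)
- the highest excess of right-handed substrate over left-handed substrate among what is left of the two up to 5.0 d

The summer run has the same free catalyst charge as the flask, though a richer charge of each substrate than the flask. At its last reading, [right-handed substrate] − [left-handed substrate] has opened at a mean 1.35 mM d⁻¹. This gap rate is what I carry, as a rough reading: each reading has a scatter of 1 percentage point, and the gap of 2.7 points is a difference of two of them. Against it stands the charge rate, both charges of the flask spread over the time allowed, 20.0 mM d⁻¹. Their ratio, 6.75%, is my own estimate of the excess at 5.0 d, with the sum of the two substrates taken as unchanged. For 99%, that gap would need the sum to fall to 6.82 mM, a fall of 93.2 mM, yet the two substrates of the summer run read a loss of 7.35 mM by 3.00 d, far less than this fall, so I say no.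

The forecast says no and 8%, within 5% to 13%, which is higher than my figure: “With so little conversion and modest selectivity, 99% is impossible.”

The flask gives no and 6.78%, inside the forecast's range .

    free catalyst + left-handed substrate ⇌ catalyst intermediate A (K = 46.0 L mol⁻¹, k = 35100 L mol⁻¹ h⁻¹)
    free catalyst + right-handed substrate ⇌ catalyst intermediate B (K = 280 L mol⁻¹, k = 34800 L mol⁻¹ h⁻¹)
    partner + catalyst intermediate A → free catalyst + left-handed product (k = 8620 L mol⁻¹ h⁻¹)
    partner + catalyst intermediate B → free catalyst + right-handed product (k = 599 L mol⁻¹ h⁻¹)
    2 free catalyst ⇌ resting dimer (K = 71000 L mol⁻¹, k = 11800 L mol⁻¹ h⁻¹)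
    gas ⇌ partner, rate k6*(csat - [partner]) (kL = 0.274 h⁻¹)
    partner → decomposed reagent (k = 0.0454 h⁻¹)

In the flask, [partner] stood at 0.00170 M at 0.500 d and 0.00175 M at 5.00 d, while catalyst intermediate B, the resting state, held 79.5% of the catalyst at the end. Partner and catalyst intermediate A made left-handed product steadily, half of that turnover being done by 2.48 d. The flask's own gap rate is 1.15 mM d⁻¹, and that gap is divided by a sum down to 84.5% of the charge. For the same flask read at 50 h, the gap rate gives 2.81%, and the flask stands at 2.63%.

(The runs are simulated on assumed constants, and the scatter is random.)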